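## Analysis of the target

The target is a labdane, a trans-decalin in which ring A is C1–C5 plus C10 and ring B is C5–C10. It carries geminal methyls on C4, methyls on C8 (C17) and C10 (C20), and the chain C11–C12=C13(C16)–C14=C15 on C9, with a (12E)-diene. Six contiguous stereocentres run round ring B: 5α-H and 10β-CH3 (trans fusion), 9α-H (chain β, equatorial), 8α-OH with 8β-CH3, 7β-OAc (equatorial) and 6β-OH (axial, syn to the axial methyls on C10 and C4). The sensitive groups are the conjugated diene (acid, electrophilic oxidants, dissolving metals), the acetate, which can migrate to the cis 6β-hydroxyl under base, and the tertiary 8α-hydroxyl, which lies 1,4 to C12 and would close a lactol or tetrahydrofuran onto an electrophilic C12. The difficulty lies in the dense oxygenation of ring B, with both secondary oxygens on the hindered β face, next to a quaternary C10 that is itself flanked by the quaternary C4, and in the need for one enantiomer. The feature used here is that ring B has the substitution pattern of an oxidised phenol: oxygen on C7, a methyl on the ortho carbon C8 and a methyl on the para carbon C10 (the pattern of 2,4-dimethylphenol), while the meta carbons C9 and C5 carry the side-chain stub and the ring A carbons. The bond C1–C10 can therefore be made by alkylating a phenoxide at its para carbon with a chain anchored on C5; the C10 methyl makes the dearomatisation permanent, and C6 and C8, still to be oxygenated, emerge as the two α-carbons of the C7 carbonyl.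

## Retrosynthetic reasoning

31 to 30: the acyl–O7 bond is cut last. In triol 30 the 7β-hydroxyl is the only unhindered secondary hydroxyl (6β-OH is axial under two syn-axial methyls, 8α-OH is tertiary), and late acetylation keeps the ester away from bases that would move it to O6.

30 to 28: the C–H bonds at C7, C6 and C5 are cut, leading back to the enolised 6,7-dione 28 (through hydroxy ketone 29). All three hydrogens lie on the α face. The forward reaction must deliver hydride twice and a proton once from that face, which the β-methyls on C10, C4 and C8 enforce. This places both hindered β-oxygens by reduction instead of by oxidation from the blocked face.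

28 to 26, 24 and 22: the C6–O and C8–O bonds are cut back to ketone 22. Both carbons are α to the C7 carbonyl, so each oxygen can come from an enolate and an electrophilic oxygen source. The forward sequence needs the kinetic enolate toward C6 first, then, with C6 occupied by its alkoxide, the enolate toward C8, attacked from the α face.

22 to 20 and 18: the C14=C15 and C12=C13 double bonds are cut by two carbonyl olefinations with 21 and 19. They are placed before any ring B hydroxyl exists, so that no 8-hydroxyl can add to C12 and no acetate meets an ylide.

18 to 17 and 16: this is a redox adjustment. The C–H bonds at C5, C6, C8 and C9 come from a dissolving-metal reduction of dienone 16, which also removes the chlorine and the benzyl group; reoxidation then gives the keto aldehyde 18. C9 is set here for good.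

16 to 14: the C1–C10 bond is cut. This is the only disconnection that turns ring B into a flat, stereocentre-free arene while keeping the C7 oxygen, the C8 and C10 methyls and the C9 and C5 substituents in place. The forward reaction must alkylate phenoxide 15 at the para carbon, on one face, with the bromide at C1.

14 to 13, 12, 11 and 9: the C6–Cl, C1–Br, C7–O and C1–O bonds are cut. Chlorine enters last at the only free ring position, the phenol oxygen replaces an aryl bromide, and the C1 oxygen comes from a terminal alkene.

9 to 7 and 4: the C3–C4 bond and then the C4–C5 bond are cut. The quaternary C4 is assembled from 5 (C4 and its two methyls) and 8 (C3 to C1) through a tertiary benzylic cation. The aryl–C4 bond comes from aryllithium 6, made from the symmetric dibromide 4 by a single halogen–metal exchange, which avoids a statistical desymmetrisation.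

4 to 3, 2 and 1: the two C–Br bonds at C5 and C7, the benzyl ether and the acid oxidation level are removed. Both bromines enter the only positions of 1 that are ortho to one methyl and para to the other.

## Alternatives that were turned down

Alternative 1: The disconnection cuts C5–C10 and C8–C9, so both rings come from an open chain. The forward key step is an intramolecular Diels–Alder reaction of trienal A2, in which the (Z)-silyloxy diene C5=C6–C7=C8 adds to the tethered (E)-enal C9=C10 to give the trans-fused A1. In its favour, it forms two rings, two bonds and four stereocentres (C5, C8, C9, C10) in one step, delivers the C8 carbinol already protected, and leaves a C6=C7 alkene where oxygen is needed. On bonds and stereocentres per step it is stronger than the chosen route. Against it, both new bonds join fully substituted carbons (C10 next to the C4 quaternary centre; C8 carrying methyl and silyloxy), and the (Z) substituent points into the diene, so the barrier is high and diene isomerisation competes. Absolute control would need a catalyst that activates a hindered β,β-disubstituted enal. The C6=C7 alkene of A1 would have to be cis-dihydroxylated on the β face, which the axial methyls on C10 and C4 block, so both C6 and C7 would need later inversion. The aldehyde carbon of A1 is C11, so a one-carbon homologation is needed before the diene. The chosen route offers a key step with one stereochemical question on a flat substrate, the C7 carbonyl from which both β-oxygens follow by α-face hydride delivery, and the C11–C12 stub already in place.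

Alternative 2: The disconnection forms C8–C9 while breaking C7–C9, so ring B comes from a five-membered ring. The forward key step is a chelation-controlled α-ketol rearrangement of the trans-hydrindane ketol A4, in which C9 migrates from C7 to the acetyl carbon C8 to give A3. In its favour, C8 (α-OH, β-CH3) is set by a suprafacial shift inside a chelate and the ring enlargement is downhill. On this point it is stronger than the chosen route, which relies on enolate face selectivity at C8 (step 16). Against it, A4 already contains C5, C9, C10 and a quaternary carbinol C7 in a strained trans-hydrindane with an angular methyl next to the C4 quaternary centre. That is harder to make than the decalin, and the origin of absolute configuration at C10 is only pushed back. Either ring bond of C7 could migrate (C6 as well as C9), and A3 still lacks the C6 oxygen, so the same C6 oxidation and double reduction as in steps 15 to 18 would follow. The chosen route reaches the same oxidation pattern with fewer steps before ring B exists, because the C7 oxygen and both ring B methyls come with the arene.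

Alternative 3: The disconnection cuts C7–C8 and C9–C10, an intermolecular [4+2] construction of ring B on a preformed ring A. The forward key step adds the 2-silyloxy diene A6 (C10=C5–C6(OSi)=C7) to the alkynoate A7 (C8≡C9) to give A5. In its favour, it is the most convergent plan: two small achiral partners, ring B, the quaternary C10, the C8 methyl and a C6 oxygen in one step, with a regiochemistry that matches the polarisation of both partners. In step economy of ring construction it beats the chosen route. Against it, the diene terminus C10 is a tetrasubstituted ring carbon next to the C4 quaternary centre, A7 is a weak β-substituted dienophile, and the reactive s-cis conformer of A6 is disfavoured by the ring methyls, so the bimolecular reaction would be slow. C10 is the only stereocentre of A5 and would need an enantioselective catalyst for this hindered pair. After the cycloaddition the oxygen sits on C6 while C7 is a methylene, so C7 and C8 would both still have to be oxidised. C11 is an ester carbon on C9, so the chain needs homologation, and the 5,8-diene must still be reduced with control at C5 and C9. The chosen route instead places the oxygen on C7, the carbon from which C6 and C8 can both be reached as enolate positions.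

Key step: step 10

Assumption: in 17, 18, 20, 22 and 24 the C8 methyl is drawn equatorial (8α) and in 17 the C7 hydroxyl equatorial (7β), as expected from the reduction; C7 is trigonal again after step 12 and C8 after step 16, so an epimer at either centre would not change the outcome.
Assumption: the sense of induction of the ammonium salt in step 10 cannot be predicted; the route is written for the pseudo-enantiomer that favours the (10R) dienone.

## Steps

Step 1
Reactants: 1 2,6-dimethylphenylacetic acid
Product: 2 2-(3,5-dibromo-2,6-dimethylphenyl)acetic acid
Conditions: Br2 (2.1 equiv), Fe powder (5 mol%), CH2Cl2, 0 °C to rt, dark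
Reagents that add atoms: bromine, BrBr
Why: Electrophilic aromatic bromination; each bromine should enter ortho to one methyl and para to the other (the pattern of the 4,6-dibromination of m-xylene), while the position para to the CH2CO2H group is meta to both methyls and stays free. The brominated carbons are C5 and C7 of ring B.

Step 2
Reactants: 2 2-(3,5-dibromo-2,6-dimethylphenyl)acetic acid
Product: 3 2-(3,5-dibromo-2,6-dimethylphenyl)ethanol
Conditions: BH3·THF (2.5 equiv), THF, 0 °C to rt; MeOH quench
Reagents that add atoms: none
Why: Borane reduction of a carboxylic acid to the primary alcohol; aryl bromides are inert to borane.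

Step 3
Reactants: 3 2-(3,5-dibromo-2,6-dimethylphenyl)ethanol
Product: 4 3-[2-(benzyloxy)ethyl]-1,5-dibromo-2,4-dimethylbenzene
Conditions: NaH (1.3 equiv), BnBr (1.2 equiv), n-Bu4NI (5 mol%), THF, 0 °C to rt
Reagents that add atoms: benzyl bromide, BrCc1ccccc1
Why: Williamson ether synthesis; the benzyl ether should survive organolithium, Lewis acid, palladium and hydroxide, and it is removed without a separate step in the dissolving-metal reduction (step 11).

Step 4
Reactants: 4 3-[2-(benzyloxy)ethyl]-1,5-dibromo-2,4-dimethylbenzene; 5 acetone
Product: 7 2-{3-[2-(benzyloxy)ethyl]-5-bromo-2,4-dimethylphenyl}propan-2-ol, via aryllithium 6 (not isolated)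
Conditions: n-BuLi (1.0 equiv), THF, −78 °C, 20 min; 5 (1.5 equiv), −78 to 0 °C; H2O
Reagents that add atoms: none
Why: Bromine–lithium exchange on a symmetric dibromide stops after one exchange, because the aryllithium is deactivated toward a second one, so no statistical mixture is expected. 1,2-Addition to acetone gives the tertiary benzylic carbinol whose carbinol carbon is C4.

Step 5
Reactants: 7 2-{3-[2-(benzyloxy)ethyl]-5-bromo-2,4-dimethylphenyl}propan-2-ol; 8 allyltrimethylsilane
Product: 9 3-[2-(benzyloxy)ethyl]-1-bromo-2,4-dimethyl-5-(2-methylpent-4-en-2-yl)benzene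
Conditions: 8 (3 equiv), BF3·OEt2 (1.5 equiv, promoter), CH2Cl2, −78 to −20 °C; aq. NaHCO3
Reagents that add atoms: none
Why: Hosomi–Sakurai-type SN1 allylation; the Lewis acid ionises the tertiary benzylic alcohol and the allylsilane traps the cation at C4, giving the quaternary carbon with C3 to C1 attached. Low temperature and excess silane should suppress elimination to the isopropenyl arene and cation–alkene dimerisation.

Step 6
Reactants: 9 3-[2-(benzyloxy)ethyl]-1-bromo-2,4-dimethyl-5-(2-methylpent-4-en-2-yl)benzene
Product: 11 4-{3-[2-(benzyloxy)ethyl]-5-bromo-2,4-dimethylphenyl}-4-methylpentan-1-ol, via alkylborane 10 (not isolated)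
Conditions: 9-BBN (1.3 equiv), THF, 0 °C to rt; then 3 M NaOH, 30% H2O2, 0 °C to rt
Reagents that add atoms: hydrogen peroxide, OO
Why: Anti-Markovnikov hydroboration–oxidation; 9-BBN places boron on the terminal carbon C1 of the monosubstituted alkene, and oxidation with retention gives the primary alcohol.

Step 7
Reactants: 11 4-{3-[2-(benzyloxy)ethyl]-5-bromo-2,4-dimethylphenyl}-4-methylpentan-1-ol
Product: 12 3-[2-(benzyloxy)ethyl]-5-(5-hydroxy-2-methylpentan-2-yl)-2,4-dimethylphenol
Conditions: Pd2(dba)3 (2 mol%), 2-di-tert-butylphosphino-2′,4′,6′-triisopropylbiphenyl (8 mol%), KOH (4 equiv), 1,4-dioxane/H2O 1:1, 100 °C; then 1 M HCl to pH 5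
Reagents that add atoms: potassium hydroxide, [K+].[OH-]
Why: Palladium-catalysed hydroxylation of an aryl bromide (C–O coupling with hydroxide); oxidative addition to zerovalent palladium is followed by C–O reductive elimination promoted by the bulky biaryl phosphine. The method tolerates an ortho methyl and a free primary alcohol, and no base-labile group is present.

Step 8
Reactants: 12 3-[2-(benzyloxy)ethyl]-5-(5-hydroxy-2-methylpentan-2-yl)-2,4-dimethylphenol
Product: 13 3-[2-(benzyloxy)ethyl]-5-(5-bromo-2-methylpentan-2-yl)-2,4-dimethylphenol
Conditions: CBr4 (1.3 equiv), PPh3 (1.3 equiv), CH2Cl2, 0 °C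
Reagents that add atoms: carbon tetrabromide, BrC(Br)(Br)Br
Why: Appel bromination; the primary alcohol is converted into the bromide under neutral conditions, and the phenol is not substituted and stays un-ionised, so it cannot cyclise.

Step 9
Reactants: 13 3-[2-(benzyloxy)ethyl]-5-(5-bromo-2-methylpentan-2-yl)-2,4-dimethylphenol
Product: 14 3-[2-(benzyloxy)ethyl]-5-(5-bromo-2-methylpentan-2-yl)-6-chloro-2,4-dimethylphenol
Conditions: N-chlorosuccinimide (1.05 equiv), TsOH·H2O (10 mol%), MeCN, 0 °C to rt, dark
Reagents that add atoms: N-chlorosuccinimide, O=C1CCC(=O)N1Cl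
Why: Electrophilic chlorination of a phenol at the only unsubstituted ring carbon, C6, ortho to the hydroxyl. One equivalent in the dark should avoid ipso attack at C10 and benzylic chlorination.

Step 10
Reactants: 14 3-[2-(benzyloxy)ethyl]-5-(5-bromo-2-methylpentan-2-yl)-6-chloro-2,4-dimethylphenol
Product: 16 (4aR)-4-[2-(benzyloxy)ethyl]-1-chloro-3,4a,8,8-tetramethyl-5,6,7,8-tetrahydronaphthalen-2(4aH)-one (labdane numbering: 12-benzyloxy-6-chloro-5,8-dien-7-one, 10β-methyl), via potassium phenoxide 15 (not isolated)
Conditions: N-(9-anthracenylmethyl)-O-allylcinchoninium or -cinchonidinium bromide (10 mol%; the pseudo-enantiomer that gives the R dienone), 50% aq. KOH (5 equiv), toluene (0.01 M), 0 °C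
Reagents that add atoms: none
Why: Proposed new method: hydroxide deprotonates the phenol at the interface, the chiral ammonium cation carries the phenoxide into toluene as a tight ion pair, and the para carbon C10 displaces bromide at C1 in an intramolecular SN2 reaction that forms the C1–C10 bond. The closest known reaction types are the base-mediated intramolecular para-alkylation of phenols to fused cyclohexadienones, which is known only in racemic form, enantioselective phase-transfer alkylation of enolates, and asymmetric dearomatisation of phenols with metal-bound allyl electrophiles. Ring A closes in a 6-exo-tet mode, helped by the geminal methyls on C4. The new stereocentre C10 arises because the two faces of the planar phenoxide are enantiotopic at C10; the face is chosen by the chiral cation paired with the oxygen, since the substrate has no other stereocentre. Para attack must beat ortho attack at C6, which is equally close to the tether; the chlorine makes C6 less nucleophilic and more hindered, and attack there would give a less stable linearly conjugated dienone with a quaternary C–Cl carbon. C-alkylation must beat O-alkylation; intramolecular O-alkylation would need an eight-membered ring bridging meta positions, and intermolecular O-alkylation is suppressed by high dilution. Because C10 bears a methyl and no hydrogen, the product cannot tautomerise back to an arene and is kept as the cross-conjugated dienone.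

Step 11
Reactants: 16 (4aR)-4-[2-(benzyloxy)ethyl]-1-chloro-3,4a,8,8-tetramethyl-5,6,7,8-tetrahydronaphthalen-2(4aH)-one
Product: 17 13,14,15,16-tetranorlabdane-7β,12-diol (5α-H, 8β-H, 9α-H, 10β-methyl)
Conditions: Li (30 equiv), NH3(l)/THF 3:1, EtOH (20 equiv, in portions), −78 to −33 °C; NH4Cl
Reagents that add atoms: none
Why: Exhaustive dissolving-metal (Birch-type) reduction, of the kind that takes steroidal 1,4-dien-3-ones to 5α-3-carbinols: the C6–Cl bond is cleaved, both enone double bonds are saturated, the ketone is reduced to the equatorial carbinol and the benzyl ether is cleaved. The β-carbons are protonated from the α face, anti to the axial C10 methyl, giving 5α-H (trans-decalin) and 9α-H with the C9 chain equatorial; this is the only step that sets C9. Driving every enolate through to the carbinol with ethanol gives one product instead of ketone/enone mixtures.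

Step 12
Reactants: 17 13,14,15,16-tetranorlabdane-7β,12-diol
Product: 18 7-oxo-13,14,15,16-tetranorlabdan-12-al
Conditions: Dess–Martin periodinane (3 equiv), NaHCO3, CH2Cl2, 0 °C to rt
Reagents that add atoms: none
Why: Dess–Martin oxidation of both hydroxyls in one operation; the equatorial 7β-hydroxyl and the C9 chain cannot bridge to a lactol, so over-oxidation to a lactone is not expected.

Step 13
Reactants: 18 7-oxo-13,14,15,16-tetranorlabdan-12-al; 19 2-(triphenylphosphoranylidene)propanal
Product: 20 (12E)-7-oxo-15-norlabd-12-en-14-al
Conditions: 19 (1.2 equiv), toluene, 90 °C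
Reagents that add atoms: none
Why: Wittig olefination with a stabilised α-methyl ylide; it reacts with the aldehyde and not with the ketone, and it should give the (E)-2-methyl enal, which fixes the C12=C13 geometry of the target.

Step 14
Reactants: 20 (12E)-7-oxo-15-norlabd-12-en-14-al; 21 methyltriphenylphosphonium bromide
Product: 22 (12E)-labda-12,14-dien-7-one (8β-H)
Conditions: 21 (1.15 equiv), KN(SiMe3)2 (1.1 equiv), THF, 0 °C; then 20, −78 to −20 °C
Reagents that add atoms: none
Why: Wittig methylenation; with about one equivalent of ylide at low temperature the aldehyde should react well before the α-branched ring ketone, and the C12=C13 geometry is not touched.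

Step 15
Reactants: 22 (12E)-labda-12,14-dien-7-one
Product: 24 (12E)-6α-hydroxylabda-12,14-dien-7-one, via potassium 6-enolate 23 (not isolated)
Conditions: KN(SiMe3)2 (1.2 equiv), THF, −78 °C; 2-(phenylsulfonyl)-3-phenyloxaziridine (1.4 equiv), −78 °C; AcOH
Reagents that add atoms: 2-(phenylsulfonyl)-3-phenyloxaziridine, O=S(=O)(c1ccccc1)N1OC1c1ccccc1
Why: Enolate hydroxylation with an N-sulfonyloxaziridine; the bulky amide base should remove a C6 methylene proton in preference to the tertiary C8 proton, and the oxidant is inert toward the diene. Oxygen enters from the α face because the β face of C6 lies under the axial methyls on C10 and C4; this centre is oxidised again in step 17.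

Step 16
Reactants: 24 (12E)-6α-hydroxylabda-12,14-dien-7-one
Product: 26 (12E)-6α,8α-dihydroxylabda-12,14-dien-7-one, via dipotassium alkoxide enolate 25 (not isolated)
Conditions: KN(SiMe3)2 (2.4 equiv), THF, −78 to −40 °C; 2-(phenylsulfonyl)-3-phenyloxaziridine (1.5 equiv), −78 °C; AcOH
Reagents that add atoms: 2-(phenylsulfonyl)-3-phenyloxaziridine, O=S(=O)(c1ccccc1)N1OC1c1ccccc1
Why: Second enolate hydroxylation; the C6 alkoxide forms first and disfavours removal of the C6 proton (which would give an enediolate), so the second equivalent of base should enolise toward C8. The oxaziridine approaches C8 from the α face, away from the syn-axial C10 methyl, which sets 8α-OH with 8β-CH3.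

Step 17
Reactants: 26 (12E)-6α,8α-dihydroxylabda-12,14-dien-7-one
Product: 28 (12E)-6,8α-dihydroxylabda-5,12,14-trien-7-one, via 6,7-dione 27 (not isolated)
Conditions: Dess–Martin periodinane (1.5 equiv), NaHCO3, CH2Cl2, 0 °C to rt; then Et3N (0.2 equiv), rt
Reagents that add atoms: none
Why: Dess–Martin oxidation of the secondary C6 carbinol; the tertiary 8-hydroxyl and the diene are inert. The 6,7-dione has only one α-hydrogen (at C5, since C8 is quaternary) and is expected to rest as the enol 28, which is why C5 is set again in step 18.

Step 18
Reactants: 28 (12E)-6,8α-dihydroxylabda-5,12,14-trien-7-one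
Product: 30 (12E)-labda-12,14-diene-6β,7β,8α-triol, via hydroxy ketone 29 (not isolated)
Conditions: NaBH4 (4 equiv), CeCl3·7H2O (1.2 equiv), MeOH/THF 4:1, −40 °C to rt
Reagents that add atoms: none
Why: Luche-type 1,2-reduction followed by a second carbonyl reduction. Hydride adds to C7 from the α face (axial attack, anti to the axial 8β-methyl) to give 7β-OH; the remaining enol ketonises with protonation of C5 from the α face, anti to the methyls on C10 and C4, restoring the more stable trans-decalin in 29. The C6 ketone is then reduced from the α face, because its β face is closed by two syn-axial methyls, giving the axial 6β-OH.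

Step 19
Reactants: 30 (12E)-labda-12,14-diene-6β,7β,8α-triol
Product: 31 (12E)-6β,8α-dihydroxylabda-12,14-dien-7β-yl acetate (the target, CNP0225877.1)
Conditions: Ac2O (1.3 equiv), pyridine, 0 °C to rt
Reagents that add atoms: acetic anhydride, CC(=O)OC(C)=O
Why: Selective acylation of the least hindered hydroxyl; 7β-OH is equatorial and secondary, 6β-OH is axial under two syn-axial methyls and 8α-OH is tertiary. Mild pyridine conditions should avoid migration of the acetate to O6.

## Compound list

1 | 2,6-dimethylphenylacetic acid | Cc1cccc(C)c1CC(=O)O | starting material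
2 | 2-(3,5-dibromo-2,6-dimethylphenyl)acetic acid | Cc1c(Br)cc(Br)c(C)c1CC(=O)O | intermediate
3 | 2-(3,5-dibromo-2,6-dimethylphenyl)ethanol | Cc1c(Br)cc(Br)c(C)c1CCO | intermediate
4 | 3-[2-(benzyloxy)ethyl]-1,5-dibromo-2,4-dimethylbenzene | Cc1c(Br)cc(Br)c(C)c1CCOCc1ccccc1 | intermediate
5 | acetone | CC(C)=O | starting material
6 | {3-[2-(benzyloxy)ethyl]-5-bromo-2,4-dimethylphenyl}lithium | [Li]c1cc(Br)c(C)c(CCOCc2ccccc2)c1C | intermediate (not isolated)
7 | 2-{3-[2-(benzyloxy)ethyl]-5-bromo-2,4-dimethylphenyl}propan-2-ol | CC(C)(O)c1cc(Br)c(C)c(CCOCc2ccccc2)c1C | intermediate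
8 | allyltrimethylsilane | C=CC[Si](C)(C)C | starting material
9 | 3-[2-(benzyloxy)ethyl]-1-bromo-2,4-dimethyl-5-(2-methylpent-4-en-2-yl)benzene | C=CCC(C)(C)c1cc(Br)c(C)c(CCOCc2ccccc2)c1C | intermediate
10 | 9-(4-{3-[2-(benzyloxy)ethyl]-5-bromo-2,4-dimethylphenyl}-4-methylpentyl)-9-borabicyclo[3.3.1]nonane | C1CC2CCCC(C1)B2CCCC(C)(C)c1cc(Br)c(C)c(CCOCc3ccccc3)c1C | intermediate (not isolated)
11 | 4-{3-[2-(benzyloxy)ethyl]-5-bromo-2,4-dimethylphenyl}-4-methylpentan-1-ol | OCCCC(C)(C)c1cc(Br)c(C)c(CCOCc2ccccc2)c1C | intermediate
12 | 3-[2-(benzyloxy)ethyl]-5-(5-hydroxy-2-methylpentan-2-yl)-2,4-dimethylphenol | OCCCC(C)(C)c1cc(O)c(C)c(CCOCc2ccccc2)c1C | intermediate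
13 | 3-[2-(benzyloxy)ethyl]-5-(5-bromo-2-methylpentan-2-yl)-2,4-dimethylphenol | BrCCCC(C)(C)c1cc(O)c(C)c(CCOCc2ccccc2)c1C | intermediate
14 | 3-[2-(benzyloxy)ethyl]-5-(5-bromo-2-methylpentan-2-yl)-6-chloro-2,4-dimethylphenol | BrCCCC(C)(C)c1c(Cl)c(O)c(C)c(CCOCc2ccccc2)c1C | intermediate (precursor of the key step)
15 | potassium 3-[2-(benzyloxy)ethyl]-5-(5-bromo-2-methylpentan-2-yl)-6-chloro-2,4-dimethylphenoxide | [K+].[O-]c1c(C)c(CCOCc2ccccc2)c(C)c(C(C)(C)CCCBr)c1Cl | intermediate (not isolated)
16 | (4aR)-4-[2-(benzyloxy)ethyl]-1-chloro-3,4a,8,8-tetramethyl-5,6,7,8-tetrahydronaphthalen-2(4aH)-one | O(Cc1ccccc1)CCC1=C(C)C(=O)C(Cl)=C2C(C)(C)CCC[C@@]21C | intermediate (product of the key step)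
17 | 13,14,15,16-tetranorlabdane-7β,12-diol (5α-H, 8β-H, 9α-H) | OCC[C@H]1[C@H](C)[C@@H](O)C[C@H]2C(C)(C)CCC[C@@]21C | intermediate
18 | 7-oxo-13,14,15,16-tetranorlabdan-12-al | O=CC[C@H]1[C@H](C)C(=O)C[C@H]2C(C)(C)CCC[C@@]21C | intermediate
19 | 2-(triphenylphosphoranylidene)propanal | CC(C=O)=P(c1ccccc1)(c1ccccc1)c1ccccc1 | starting material
20 | (12E)-7-oxo-15-norlabd-12-en-14-al | O=C/C(C)=C/C[C@H]1[C@H](C)C(=O)C[C@H]2C(C)(C)CCC[C@@]21C | intermediate
21 | methyltriphenylphosphonium bromide | C[P+](c1ccccc1)(c1ccccc1)c1ccccc1.[Br-] | starting material
22 | (12E)-labda-12,14-dien-7-one (8β-H) | C=C/C(C)=C/C[C@H]1[C@H](C)C(=O)C[C@H]2C(C)(C)CCC[C@@]21C | intermediate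
23 | potassium (12E)-labda-6,12,14-trien-7-olate | C=C/C(C)=C/C[C@H]1[C@H](C)C([O-])=C[C@H]2C(C)(C)CCC[C@@]21C.[K+] | intermediate (not isolated)
24 | (12E)-6α-hydroxylabda-12,14-dien-7-one | C=C/C(C)=C/C[C@H]1[C@H](C)C(=O)[C@H](O)[C@H]2C(C)(C)CCC[C@@]21C | intermediate
25 | dipotassium (12E)-labda-7,12,14-triene-6α,7-diolate | C=C/C(C)=C/C[C@H]1C(C)=C([O-])[C@H]([O-])[C@H]2C(C)(C)CCC[C@@]21C.[K+].[K+] | intermediate (not isolated)
26 | (12E)-6α,8α-dihydroxylabda-12,14-dien-7-one | C=C/C(C)=C/C[C@H]1[C@](C)(O)C(=O)[C@H](O)[C@H]2C(C)(C)CCC[C@@]21C | intermediate
27 | (12E)-8α-hydroxylabda-12,14-diene-6,7-dione | C=C/C(C)=C/C[C@H]1[C@](C)(O)C(=O)C(=O)[C@H]2C(C)(C)CCC[C@@]21C | intermediate (not isolated)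
28 | (12E)-6,8α-dihydroxylabda-5,12,14-trien-7-one | C=C/C(C)=C/C[C@H]1[C@](C)(O)C(=O)C(O)=C2C(C)(C)CCC[C@@]21C | intermediate
29 | (12E)-7β,8α-dihydroxylabda-12,14-dien-6-one | C=C/C(C)=C/C[C@H]1[C@](C)(O)[C@@H](O)C(=O)[C@H]2C(C)(C)CCC[C@@]21C | intermediate (not isolated)
30 | (12E)-labda-12,14-diene-6β,7β,8α-triol | C=C/C(C)=C/C[C@H]1[C@](C)(O)[C@@H](O)[C@@H](O)[C@H]2C(C)(C)CCC[C@@]21C | intermediate
31 | (12E)-6β,8α-dihydroxylabda-12,14-dien-7β-yl acetate | C=C/C(C)=C/C[C@H]1[C@](C)(O)[C@@H](OC(C)=O)[C@@H](O)[C@H]2C(C)(C)CCC[C@@]21C | target

## Step count and least certain steps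

Total step count: 19. Longest linear sequence: 19 steps (from 1 to 31).

Step 10 (key step). The most likely failure is weak facial discrimination: the chiral cation is paired with the oxygen, while the bond forms at the remote para carbon through a flexible four-atom tether, and an uncatalysed interfacial reaction gives racemate. Competing processes are alkylation between two molecules at oxygen and attack through the chlorine-bearing ortho carbon. Fallback with known chemistry: starting from 14, cyclise with KOt-Bu in t-BuOH at high dilution (the known racemic base-mediated para-alkylation of phenols) to racemic dienone F1, separate the enantiomers by preparative chromatography on a chiral stationary phase, and rejoin the route at 16.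

Step 18. What may go wrong is loss of the trans ring fusion when C5 is protonated during ketonisation, hydride delivery to C7 from the β face, or retro-aldol opening of the β-hydroxy ketone stage under basic borohydride. Fallback that never trigonalises C5: starting from 26, silylate the secondary 6α-hydroxyl (Et3SiCl, imidazole) to silyl ether F2, reduce C7 with NaBH4 from the α face to diol F3, and acetylate O7 (Ac2O, 4-dimethylaminopyridine) to acetate F4. Then remove the silyl group (HF·pyridine) to hydroxy acetate F5, oxidise C6 with Dess–Martin periodinane to keto acetate F6, and reduce with NaBH4/CeCl3·7H2O at −40 °C from the α face. This arrives directly at 31.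

Step 16. What may go wrong is enolisation toward C6 (scrambling the ketol through an enediolate), slow removal of the hindered tertiary C8 proton, or attack on the β face. Fallback that leaves C8 as the only position an electrophile can reach: starting from 24, oxidise with Dess–Martin periodinane to the enolised dione F7, form its dianion with LiN(i-Pr)2 (2.5 equiv) and hydroxylate with the same oxaziridine. In the dianion C5 is shielded by two quaternary neighbours, so oxygen should enter at C8; the product is 28, where the route is rejoined.

Step 11. What may go wrong is incomplete or uneven reduction (mixtures of ketone and carbinol stages), radical-anion coupling, fragmentation at C10 with rearomatisation, or protonation of C9 from the β face. Fallback by catalytic hydrogenation: starting from 16, hydrogenate over Pd/C (H2, 50 bar, Et3N, EtOH, 50 °C; then NaOMe, MeOH). Hydrogen should add to both double bonds from the α face, opposite the C10 methyl, with hydrogenolysis of the C–Cl bond and the benzyl ether, giving hydroxy ketone F8. Dess–Martin oxidation then gives 18.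

Step 14. What may go wrong is loss of chemoselectivity, with methylenation or enolisation of the C7 ketone by the basic ylide. Fallback that keeps C7 as a carbinol during both olefinations: starting from 17, oxidise only the primary alcohol (TEMPO cat., PhI(OAc)2) to hydroxy aldehyde F9, olefinate with 19 to hydroxy enal F10, methylenate with the ylide from 21 to dienol F11, and oxidise with Dess–Martin periodinane to 22.

## Further compounds

F1 | step 10 | racemic 4-[2-(benzyloxy)ethyl]-1-chloro-3,4a,8,8-tetramethyl-5,6,7,8-tetrahydronaphthalen-2(4aH)-one | O(Cc1ccccc1)CCC1=C(C)C(=O)C(Cl)=C2C(C)(C)CCCC21C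
F2 | step 18 | (12E)-8α-hydroxy-6α-(triethylsilyloxy)labda-12,14-dien-7-one | C=C/C(C)=C/C[C@H]1[C@](C)(O)C(=O)[C@H](O[Si](CC)(CC)CC)[C@H]2C(C)(C)CCC[C@@]21C
F3 | step 18 | (12E)-6α-(triethylsilyloxy)labda-12,14-diene-7β,8α-diol | C=C/C(C)=C/C[C@H]1[C@](C)(O)[C@@H](O)[C@H](O[Si](CC)(CC)CC)[C@H]2C(C)(C)CCC[C@@]21C
F4 | step 18 | (12E)-8α-hydroxy-6α-(triethylsilyloxy)labda-12,14-dien-7β-yl acetate | C=C/C(C)=C/C[C@H]1[C@](C)(O)[C@@H](OC(C)=O)[C@H](O[Si](CC)(CC)CC)[C@H]2C(C)(C)CCC[C@@]21C
F5 | step 18 | (12E)-6α,8α-dihydroxylabda-12,14-dien-7β-yl acetate | C=C/C(C)=C/C[C@H]1[C@](C)(O)[C@@H](OC(C)=O)[C@H](O)[C@H]2C(C)(C)CCC[C@@]21C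
F6 | step 18 | (12E)-8α-hydroxy-6-oxolabda-12,14-dien-7β-yl acetate | C=C/C(C)=C/C[C@H]1[C@](C)(O)[C@@H](OC(C)=O)C(=O)[C@H]2C(C)(C)CCC[C@@]21C
F7 | step 16 | (12E)-6-hydroxylabda-5,12,14-trien-7-one (8β-H) | C=C/C(C)=C/C[C@H]1[C@H](C)C(=O)C(O)=C2C(C)(C)CCC[C@@]21C
F8 | step 11 | 12-hydroxy-13,14,15,16-tetranorlabdan-7-one | OCC[C@H]1[C@H](C)C(=O)C[C@H]2C(C)(C)CCC[C@@]21C
F9 | step 14 | 7β-hydroxy-13,14,15,16-tetranorlabdan-12-al | O=CC[C@H]1[C@H](C)[C@@H](O)C[C@H]2C(C)(C)CCC[C@@]21C
F10 | step 14 | (12E)-7β-hydroxy-15-norlabd-12-en-14-al | O=C/C(C)=C/C[C@H]1[C@H](C)[C@@H](O)C[C@H]2C(C)(C)CCC[C@@]21C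
F11 | step 14 | (12E)-labda-12,14-dien-7β-ol | C=C/C(C)=C/C[C@H]1[C@H](C)[C@@H](O)C[C@H]2C(C)(C)CCC[C@@]21C
A1 | alternative 1 | 8α-(tert-butyldimethylsilyloxy)-12,13,14,15,16-pentanorlabd-6-en-11-al | O=C[C@H]1[C@](C)(O[Si](C)(C)C(C)(C)C)C=C[C@H]2C(C)(C)CCC[C@@]21C
A2 | alternative 1 | (2E,8E,10Z)-11-(tert-butyldimethylsilyloxy)-3,7,7-trimethyldodeca-2,8,10-trienal | O=C/C=C(C)/CCCC(C)(C)/C=C/C=C(C)\O[Si](C)(C)C(C)(C)C
A3 | alternative 2 | 12-(tert-butyldimethylsilyloxy)-8α-hydroxy-13,14,15,16-tetranorlabdan-7-one | CC(C)(C)[Si](C)(C)OCC[C@H]1[C@](C)(O)C(=O)C[C@H]2C(C)(C)CCC[C@@]21C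
A4 | alternative 2 | trans-hydrindane ketol with ring B contracted to C5, C6, C7, C9, C10: 7β-acetyl-7α-hydroxy, C9 bearing CH2CH2OSi(t-Bu)Me2 | CC(C)(C)[Si](C)(C)OCC[C@H]1[C@](C(C)=O)(O)C[C@H]2C(C)(C)CCC[C@@]21C
A5 | alternative 3 | methyl 6-(tert-butyldimethylsilyloxy)-12,13,14,15,16-pentanorlabda-5,8-dien-11-oate | COC(=O)C1=C(C)CC(O[Si](C)(C)C(C)(C)C)=C2C(C)(C)CCC[C@@]21C
A6 | alternative 3 | tert-butyldimethyl{[1-(2,6,6-trimethylcyclohex-1-en-1-yl)vinyl]oxy}silane | C=C(O[Si](C)(C)C(C)(C)C)C1=C(C)CCCC1(C)C
A7 | alternative 3 | methyl but-2-ynoate | CC#CC(=O)OC
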